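**Retrosynthetic overview**

- The strategy rests on ring A of the chromen-4-one: O1 (on C8a) and the C4 carbonyl (on C4a) sit on adjacent carbons, with the C5 oxygen directly beside C4a, which is the pattern a 3-alkoxyaryne delivers. C2, which carries the 4-hydroxyphenoxy group, is at the oxidation level of an ynol ether carbon.
- Last disconnection: both phenols (C5–OH, ring B C4'–OH) are unmasked from their methoxymethyl (MOM) ethers; the C7 prenyl ether is carried through.
- Key disconnection: C8a–O1, C4a–C4 and O1–C2 are cut together, giving an aryne (from a 2-silylaryl triflate) and a 3-aryloxypropiolic acid.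
- The triflate comes from 3,5-bis(benzyloxy)phenol (MOM protection, debenzylation, mono-prenylation, carbamate-directed ortho-silylation, triflation). The acid comes from 4-(benzyloxy)phenol (MOM protection, debenzylation, dichlorovinyl ether, lithium aryloxyacetylide, CO2).
- Ring order: both benzene rings are purchased; the pyranone (ring C) is the only ring made, closed in the key step.

Key step: step 11

Assumption: the aryloxypropiolic acid is taken to survive a brief cold acidic extraction and is used within hours without purification. "Prenyl" means 3-methylbut-2-en-1-yl throughout.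

**Route**

Step 1
Reactants: 1 3,5-bis(benzyloxy)phenol
Product: 2 1,3-bis(benzyloxy)-5-(methoxymethoxy)benzene
Conditions: MOMCl, i-Pr2NEt, CH2Cl2, 0 °C to rt
Reagents that add atoms: chloromethyl methyl ether, COCCl
Why: Williamson-type O-alkylation of the only free phenol with the reactive α-chloro ether under amine base should give the mixed acetal, the benzyl ethers being inert.

Step 2
Reactants: 2 1,3-bis(benzyloxy)-5-(methoxymethoxy)benzene
Product: 3 5-(methoxymethoxy)benzene-1,3-diol
Conditions: H2 (1 atm), 10% Pd/C, EtOAc, rt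
Reagents that add atoms: none
Why: Catalytic hydrogenolysis cleaves both benzylic C–O bonds under neutral conditions that leave the MOM acetal untouched, giving a resorcinol with two equivalent hydroxyls.

Step 3
Reactants: 3 5-(methoxymethoxy)benzene-1,3-diol and 4 prenyl bromide (0.9 equiv)
Product: 5 3-(methoxymethoxy)-5-[(3-methylbut-2-en-1-yl)oxy]phenol
Conditions: K2CO3, acetone, rt to 40 °C; chromatography removes the bis-ether, recovered 3 is recycled
Reagents that add atoms: none
Why: Williamson etherification (SN2 at the primary allylic carbon) of one of two equivalent phenoxides, with the bromide limiting so that the mono-ether should dominate, and carbonate in acetone favouring O- over C-alkylation.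

Step 4
Reactants: 5 3-(methoxymethoxy)-5-[(3-methylbut-2-en-1-yl)oxy]phenol
Product: 6 3-(methoxymethoxy)-5-[(3-methylbut-2-en-1-yl)oxy]phenyl N-isopropylcarbamate
Conditions: i-PrNCO, Et3N (cat.), CH2Cl2, rt
Reagents that add atoms: isopropyl isocyanate, CC(C)N=C=O
Why: Base-catalysed addition of the phenol O–H across the isocyanate gives the N-monoalkyl carbamate, a strong metalation director that is later removable under mild base.

Step 5
Reactants: 6 3-(methoxymethoxy)-5-[(3-methylbut-2-en-1-yl)oxy]phenyl N-isopropylcarbamate
Product: 10 3-(methoxymethoxy)-5-[(3-methylbut-2-en-1-yl)oxy]-2-(trimethylsilyl)phenyl N-isopropylcarbamate, via N-silyl carbamate 7 (not isolated), via ortho-lithiated N-silyl carbamate 8 (not isolated), via N,C-bis(trimethylsilyl) carbamate 9 (not isolated)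
Conditions: TMSOTf, TMEDA, Et2O, 0 °C to rt; n-BuLi, TMEDA, −78 °C; TMSCl, −78 °C to rt; aq. NH4Cl work-up
Reagents that add atoms: chlorotrimethylsilane, C[Si](C)(C)Cl
Why: Directed ortho-metalation: in situ N-silylation masks the N–H, n-BuLi/TMEDA at low temperature should remove the ring proton flanked by the carbamate and the chelating MOM acetal (a better lithium ligand than the prenyl ether, so this doubly activated site is preferred), TMSCl traps the aryllithium, and the N–Si bond hydrolyses on work-up.

Step 6
Reactants: 10 3-(methoxymethoxy)-5-[(3-methylbut-2-en-1-yl)oxy]-2-(trimethylsilyl)phenyl N-isopropylcarbamate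
Product: 12 3-(methoxymethoxy)-5-[(3-methylbut-2-en-1-yl)oxy]-2-(trimethylsilyl)phenyl trifluoromethanesulfonate, via amidinium silylphenoxide 11 (not isolated)
Conditions: DBU, Et2NH, MeCN, 40 °C; then PhNTf2, rt
Reagents that add atoms: N-phenylbis(trifluoromethanesulfonimide), O=S(=O)(N(c1ccccc1)S(=O)(=O)C(F)(F)F)C(F)(F)F
Why: Deprotonation of the carbamate N–H triggers E1cB loss of isopropyl isocyanate (scavenged by diethylamine as a urea), and the hindered phenoxide is O-sulfonylated in the same flask by the mild triflyl donor without disturbing the aryl–silicon bond.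

Step 7
Reactants: 13 4-(benzyloxy)phenol
Product: 14 1-(benzyloxy)-4-(methoxymethoxy)benzene
Conditions: MOMCl, i-Pr2NEt, CH2Cl2, 0 °C to rt
Reagents that add atoms: chloromethyl methyl ether, COCCl
Why: The same Williamson-type acetal formation on the free phenol, giving a base-stable protecting group that tolerates the organolithium and fluoride steps ahead.

Step 8
Reactants: 14 1-(benzyloxy)-4-(methoxymethoxy)benzene
Product: 15 4-(methoxymethoxy)phenol
Conditions: H2 (1 atm), 10% Pd/C, EtOAc, rt
Reagents that add atoms: none
Why: Hydrogenolysis of the benzyl ether under neutral conditions frees one phenol while the MOM acetal stays in place.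

Step 9
Reactants: 15 4-(methoxymethoxy)phenol and 16 trichloroethylene
Product: 18 1-{[(E)-1,2-dichloroethenyl]oxy}-4-(methoxymethoxy)benzene, via dichloroacetylene 17 (not isolated)
Conditions: K2CO3, DMF, 70 °C (closed vessel; the toxic haloalkyne is generated and consumed in solution only)
Reagents that add atoms: none
Why: Carbonate dehydrochlorinates trichloroethylene to dichloroacetylene, and anti nucleophilic addition of the phenoxide to this haloalkyne followed by protonation should give the (E)-1,2-dichlorovinyl ether.

Step 10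
Reactants: 18 1-{[(E)-1,2-dichloroethenyl]oxy}-4-(methoxymethoxy)benzene
Product: 22 3-[4-(methoxymethoxy)phenoxy]prop-2-ynoic acid, via aryloxy chloroalkyne 19 (not isolated), via lithium aryloxyacetylide 20 (not isolated), via lithium aryloxypropiolate 21 (not isolated)
Conditions: n-BuLi (2.1 equiv, titrated), THF, −78 °C; dry CO2, −78 to −20 °C; cold dilute aq. HCl to pH 3, extraction at 0 °C, used at once
Reagents that add atoms: carbon dioxide, O=C=O
Why: One equivalent of n-BuLi removes the vinylic proton with β-elimination of chloride, a second effects chlorine–lithium exchange to the lithium acetylide, and acetylide carboxylation with CO2 gives the propiolate; n-BuLi is kept near two equivalents so that no pentanoic acid is carried into step 11.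

Step 11
Reactants: 12 3-(methoxymethoxy)-5-[(3-methylbut-2-en-1-yl)oxy]-2-(trimethylsilyl)phenyl trifluoromethanesulfonate (1.2 equiv) and 22 3-[4-(methoxymethoxy)phenoxy]prop-2-ynoic acid
Product: 27 5-(methoxymethoxy)-2-[4-(methoxymethoxy)phenoxy]-7-[(3-methylbut-2-en-1-yl)oxy]-4H-chromen-4-one, via aryne 23 (not isolated), via ortho-cesiated aryl ester 24 (not isolated), via benzoxetene alkoxide 25 (not isolated), via ynone phenoxide 26 (not isolated)
Conditions: CsF (4 equiv), THF, sealed tube, 80 °C rising to 110 °C
Reagents that add atoms: none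
Why: Proposed new method: fluoride removes the silyl group of 12 and expels triflate to give aryne 23, whose triple bond spans the future C4a and C8a; the cesium carboxylate of 22 adds through oxygen to the aryne carbon remote from the MOM ether (future C8a), leaving aryl anion 24 at the carbon flanked by that ether (future C4a). The anion attacks its own ester carbonyl and the strained four-membered alkoxide 25 opens to ynone phenoxide 26, so that C8a–O1 and C4a–C4 arise by net insertion of the aryne into the acyl C–O bond. The closest known reaction type is the C–O insertion of arynes from silylaryl triflates into carboxylic acids to give o-hydroxyaryl ketones, which with arylpropiolic acids runs on to flavones in the same flask; an acid bearing an ynol ether at the β-carbon has not been used in it. The pyranone, the only ring formed, closes by 6-endo-dig oxa-Michael addition of the phenoxide to the aryloxy-bearing alkyne carbon, the electrophilic end of the push–pull ynone, and protonation at C3 by the bifluoride generated from the acid gives 27. No stereocenter is created. The step needs O-attack at C8a and 6-endo rather than 5-exo closure: the first is secured by the inductively withdrawing C5 alkoxy group beside the aryne, which polarises the triple bond and stabilises the ortho anion, the second by carbonyl stabilisation of the allenolate that only β-attack produces.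

Step 12
Reactants: 27 5-(methoxymethoxy)-2-[4-(methoxymethoxy)phenoxy]-7-[(3-methylbut-2-en-1-yl)oxy]-4H-chromen-4-one
Product: 29 5-hydroxy-2-(4-hydroxyphenoxy)-7-[(3-methylbut-2-en-1-yl)oxy]-4H-chromen-4-one, via bis(trimethylsilyl) ether 28 (not isolated)
Conditions: TMSOTf, 2,2'-bipyridyl, MeCN, 0 °C to rt; then H2O
Reagents that add atoms: none
Why: Silyl triflate–bipyridyl deprotection of aryl MOM acetals converts both into aryl silyl ethers by transfer of the methoxymethyl unit to the pyridine nitrogen under buffered, aprotic conditions, and water then hydrolyses the O–Si bonds; the lack of free protic acid and of an external nucleophile should spare the prenyl ether and the C2 aryloxy linkage.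

**Compound list**

1 | 3,5-bis(benzyloxy)phenol | Oc1cc(OCc2ccccc2)cc(OCc2ccccc2)c1 | starting material
2 | 1,3-bis(benzyloxy)-5-(methoxymethoxy)benzene | COCOc1cc(OCc2ccccc2)cc(OCc2ccccc2)c1 | intermediate
3 | 5-(methoxymethoxy)benzene-1,3-diol | COCOc1cc(O)cc(O)c1 | intermediate
4 | prenyl bromide (1-bromo-3-methylbut-2-ene) | CC(C)=CCBr | starting material
5 | 3-(methoxymethoxy)-5-[(3-methylbut-2-en-1-yl)oxy]phenol | COCOc1cc(O)cc(OCC=C(C)C)c1 | intermediate
6 | 3-(methoxymethoxy)-5-[(3-methylbut-2-en-1-yl)oxy]phenyl N-isopropylcarbamate | CC(C)NC(=O)Oc1cc(OCOC)cc(OCC=C(C)C)c1 | intermediate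
7 | 3-(methoxymethoxy)-5-(prenyloxy)phenyl N-isopropyl-N-(trimethylsilyl)carbamate | CC(C)N(C(=O)Oc1cc(OCOC)cc(OCC=C(C)C)c1)[Si](C)(C)C | intermediate (not isolated)
8 | 2-lithio-3-(methoxymethoxy)-5-(prenyloxy)phenyl N-isopropyl-N-(trimethylsilyl)carbamate (lithium on the ring carbon between the carbamate and the MOM ether) | CC(C)N(C(=O)Oc1cc(OCC=C(C)C)cc(OCOC)c1[Li])[Si](C)(C)C | intermediate (not isolated)
9 | 3-(methoxymethoxy)-5-(prenyloxy)-2-(trimethylsilyl)phenyl N-isopropyl-N-(trimethylsilyl)carbamate | CC(C)N(C(=O)Oc1cc(OCC=C(C)C)cc(OCOC)c1[Si](C)(C)C)[Si](C)(C)C | intermediate (not isolated)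
10 | 3-(methoxymethoxy)-5-[(3-methylbut-2-en-1-yl)oxy]-2-(trimethylsilyl)phenyl N-isopropylcarbamate | CC(C)NC(=O)Oc1cc(OCC=C(C)C)cc(OCOC)c1[Si](C)(C)C | intermediate
11 | DBU-H 3-(methoxymethoxy)-5-(prenyloxy)-2-(trimethylsilyl)phenoxide | [O-]c1cc(OCC=C(C)C)cc(OCOC)c1[Si](C)(C)C.C1CCC2=[NH+]CCCN2CC1 | intermediate (not isolated)
12 | 3-(methoxymethoxy)-5-[(3-methylbut-2-en-1-yl)oxy]-2-(trimethylsilyl)phenyl trifluoromethanesulfonate | COCOc1cc(OCC=C(C)C)cc(OS(=O)(=O)C(F)(F)F)c1[Si](C)(C)C | intermediate
13 | 4-(benzyloxy)phenol | Oc1ccc(OCc2ccccc2)cc1 | starting material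
14 | 1-(benzyloxy)-4-(methoxymethoxy)benzene | COCOc1ccc(OCc2ccccc2)cc1 | intermediate
15 | 4-(methoxymethoxy)phenol | COCOc1ccc(O)cc1 | intermediate
16 | trichloroethylene | ClC=C(Cl)Cl | starting material
17 | dichloroacetylene | ClC#CCl | intermediate (not isolated)
18 | 1-{[(E)-1,2-dichloroethenyl]oxy}-4-(methoxymethoxy)benzene | COCOc1ccc(O/C(Cl)=C\Cl)cc1 | intermediate
19 | 1-[(chloroethynyl)oxy]-4-(methoxymethoxy)benzene | COCOc1ccc(OC#CCl)cc1 | intermediate (not isolated)
20 | lithium [4-(methoxymethoxy)phenoxy]acetylide | COCOc1ccc(OC#C[Li])cc1 | intermediate (not isolated)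
21 | lithium 3-[4-(methoxymethoxy)phenoxy]prop-2-ynoate | COCOc1ccc(OC#CC(=O)[O-])cc1.[Li+] | intermediate (not isolated)
22 | 3-[4-(methoxymethoxy)phenoxy]prop-2-ynoic acid | COCOc1ccc(OC#CC(=O)O)cc1 | intermediate
23 | 3-(methoxymethoxy)-5-(prenyloxy)benzyne (triple bond between the former C–OTf and C–Si carbons) | COCOC1=CC(OCC=C(C)C)=CC#C1 | intermediate (not isolated)
24 | cesium 2-(methoxymethoxy)-4-(prenyloxy)-6-{3-[4-(methoxymethoxy)phenoxy]prop-2-ynoyloxy}phenide | COCOc1ccc(OC#CC(=O)Oc2cc(OCC=C(C)C)cc(OCOC)[c-]2)cc1.[Cs+] | intermediate (not isolated)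
25 | cesium 3-(methoxymethoxy)-5-(prenyloxy)-2-{[4-(methoxymethoxy)phenoxy]ethynyl}-2H-benzoxet-2-olate | COCOc1ccc(OC#CC2([O-])Oc3cc(OCC=C(C)C)cc(OCOC)c32)cc1.[Cs+] | intermediate (not isolated)
26 | cesium 3-(methoxymethoxy)-2-{3-[4-(methoxymethoxy)phenoxy]prop-2-ynoyl}-5-(prenyloxy)phenoxide | COCOc1ccc(OC#CC(=O)c2c(OCOC)cc(OCC=C(C)C)cc2[O-])cc1.[Cs+] | intermediate (not isolated)
27 | 5-(methoxymethoxy)-2-[4-(methoxymethoxy)phenoxy]-7-[(3-methylbut-2-en-1-yl)oxy]-4H-chromen-4-one | COCOc1cc(OCC=C(C)C)cc2oc(Oc3ccc(OCOC)cc3)cc(=O)c12 | intermediate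
28 | 7-(prenyloxy)-5-(trimethylsilyloxy)-2-[4-(trimethylsilyloxy)phenoxy]-4H-chromen-4-one | CC(C)=CCOc1cc(O[Si](C)(C)C)c2c(=O)cc(Oc3ccc(O[Si](C)(C)C)cc3)oc2c1 | intermediate (not isolated)
29 | 5-hydroxy-2-(4-hydroxyphenoxy)-7-[(3-methylbut-2-en-1-yl)oxy]-4H-chromen-4-one (CNP0286955.0) | CC(C)=CCOc1cc(O)c2c(=O)cc(Oc3ccc(O)cc3)oc2c1 | target

**Step count and risks**

Total steps: 12. Longest linear sequence: 8 steps (steps 1–6, 11, 12); the acid branch (steps 7–10) joins at step 11.

Steps most likely to fail:

1. Step 11 (new method). The ynol ether acid may decarboxylate or suffer conjugate addition of fluoride or carboxylate before O-arylation, or the aryl anion may be protonated to an aryl ester instead of transferring the acyl group. The fallback uses known chemistry, sets out from triflate 12 (with phenol 15 as the ring B source, so step 10 is bypassed) and returns at 27. Aryne C–O insertion of 12 with acetic acid (CsF, THF, heat) should give 1-{2-hydroxy-6-(methoxymethoxy)-4-[(3-methylbut-2-en-1-yl)oxy]phenyl}ethan-1-one F1. Condensation with CS2 and KOt-Bu in THF closes the ring to 4-hydroxy-5-(methoxymethoxy)-7-(prenyloxy)-2H-chromene-2-thione F2. S-Methylation (MeI, K2CO3, acetone) gives 5-(methoxymethoxy)-2-(methylsulfanyl)-7-(prenyloxy)-4H-chromen-4-one F3. Sulfur oxidation that tolerates the alkene ((NH4)6Mo7O24·4H2O cat., H2O2, EtOH) gives 5-(methoxymethoxy)-2-(methylsulfonyl)-7-(prenyloxy)-4H-chromen-4-one F4. The potassium phenoxide of 15 (K2CO3, DMF, rt) then displaces methanesulfinate at C2 by addition–elimination to give 27.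

2. Step 5. Metalation may be divided between the two carbamate-flanked ring positions, and the prenyl ether may be eroded by base-induced elimination under n-BuLi. The fallback sets out from diol 3 and returns at 10, with the prenyl group introduced only after the lithiation. Mono-silylation of 3 (TIPSCl, imidazole, DMF) gives 3-(methoxymethoxy)-5-[(triisopropylsilyl)oxy]phenol F5. Carbamoylation (i-PrNCO, Et3N cat.) gives 3-(methoxymethoxy)-5-[(triisopropylsilyl)oxy]phenyl N-isopropylcarbamate F6. The same N-silylation/lithiation/TMSCl sequence, now steered only to the carbon between carbamate and MOM ether because the bulky silyl ether shields its own neighbours, gives 3-(methoxymethoxy)-5-[(triisopropylsilyl)oxy]-2-(trimethylsilyl)phenyl N-isopropylcarbamate F7. Buffered desilylation of the aryl silyl ether (TBAF/AcOH, THF, 0 °C) gives 5-hydroxy-3-(methoxymethoxy)-2-(trimethylsilyl)phenyl N-isopropylcarbamate F8. Prenylation with 4 (K2CO3, acetone, rt) gives 10.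

3. Step 12. The prenyl ether may be partly lost under Lewis-acidic activation, the C2 aryloxy bond may be solvolysed on aqueous quench, or the ring B MOM ether may cleave incompletely. The fallback sets out from 27 and returns at target 29 by removing all three ether groups deliberately and re-installing the prenyl group selectively. BCl3 with pentamethylbenzene as cation trap (CH2Cl2, −78 to 0 °C) should give 5,7-dihydroxy-2-(4-hydroxyphenoxy)-4H-chromen-4-one F9. One equivalent each of K2CO3 and prenyl bromide 4 (acetone, rt) should then alkylate the C7 hydroxyl, the most acidic one (vinylogous acid), in preference to the chelated C5–OH and the ordinary ring B phenol, giving 29.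

**Further compounds**

F1 | step 11 | 1-{2-hydroxy-6-(methoxymethoxy)-4-[(3-methylbut-2-en-1-yl)oxy]phenyl}ethan-1-one | CC(=O)c1c(O)cc(OCC=C(C)C)cc1OCOC
F2 | step 11 | 4-hydroxy-5-(methoxymethoxy)-7-[(3-methylbut-2-en-1-yl)oxy]-2H-chromene-2-thione | COCOc1cc(OCC=C(C)C)cc2oc(=S)cc(O)c12
F3 | step 11 | 5-(methoxymethoxy)-2-(methylsulfanyl)-7-[(3-methylbut-2-en-1-yl)oxy]-4H-chromen-4-one | COCOc1cc(OCC=C(C)C)cc2oc(SC)cc(=O)c12
F4 | step 11 | 5-(methoxymethoxy)-2-(methylsulfonyl)-7-[(3-methylbut-2-en-1-yl)oxy]-4H-chromen-4-one | COCOc1cc(OCC=C(C)C)cc2oc(S(C)(=O)=O)cc(=O)c12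
F5 | step 5 | 3-(methoxymethoxy)-5-[(triisopropylsilyl)oxy]phenol | COCOc1cc(O)cc(O[Si](C(C)C)(C(C)C)C(C)C)c1
F6 | step 5 | 3-(methoxymethoxy)-5-[(triisopropylsilyl)oxy]phenyl N-isopropylcarbamate | CC(C)NC(=O)Oc1cc(OCOC)cc(O[Si](C(C)C)(C(C)C)C(C)C)c1
F7 | step 5 | 3-(methoxymethoxy)-5-[(triisopropylsilyl)oxy]-2-(trimethylsilyl)phenyl N-isopropylcarbamate | CC(C)NC(=O)Oc1cc(O[Si](C(C)C)(C(C)C)C(C)C)cc(OCOC)c1[Si](C)(C)C
F8 | step 5 | 5-hydroxy-3-(methoxymethoxy)-2-(trimethylsilyl)phenyl N-isopropylcarbamate | CC(C)NC(=O)Oc1cc(O)cc(OCOC)c1[Si](C)(C)C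
F9 | step 12 | 5,7-dihydroxy-2-(4-hydroxyphenoxy)-4H-chromen-4-one | O=c1cc(Oc2ccc(O)cc2)oc2cc(O)cc(O)c12
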